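**Retrosynthetic overview**

1. Numbering (decalin): ring A = C1–C2–C3(=O)–C4(CH2CH2CO2H)–C5(Me)–C10(H); ring B = C5–C6–C7–C8(Me)–C9(Me, CH2Ar)–C10; β is the face of the C5 methyl group.
2. Endgame disconnections: O–Me of the hydroquinone, a temporary C7 sulfonyl group, the benzylic CH2 (from an aryl ketone) and the C4 side chain (Mukaiyama–Michael on the C3 silyl enol ether) lead back to tricyclic sulfone 17.
3. Key disconnection: C5–C6 and C8–C9 of ring B, formed together when the three-carbon unit C6–C7–C8 (with the C8 methyl), supplied as bis-sulfone 15, is inserted into the C5–C9 bond of aryl cyclopropyl ketone 10.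
4. Enabling feature: C5 and C9, the two methyl-bearing quaternary carbons of ring B, are 1,3-related across C10–H; C9 carries the benzylic carbon (held as an aryl ketone) and C5 is allylic to the C3–O/C4 enol ether of ring A, so a temporary C5–C9 bond (cyclopropane C5–C10–C9 fused to ring A) can be opened by one electron into a C9 enolate and a C5 allyl radical.
5. Ring order: ring A (3-methylcyclohexenone) → temporary cyclopropane (asymmetric carbene addition, sets C10) → arene attached → ring B (key step) → side chain, reductions, deprotection.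

Key step: step 10

Assumption: the enantiomer of Rh2(PTTL)4 used in step 5 is the one that delivers the (1S,6S) product 9.

**Route**

Step 1
Reactants: 1 2-bromo-6-methylphenol
Product: 2 2-bromo-6-methylcyclohexa-2,5-diene-1,4-dione
Conditions: ON(SO3K)2 (2.2 equiv), KH2PO4, acetone/H2O, 23 °C
Reagents that add atoms: potassium nitrosodisulfonate, [K+].[K+].[O]N(S(=O)(=O)[O-])S(=O)(=O)[O-]
Why: Teuber oxidation: the nitrosodisulfonate radical oxidises a phenol with a free para position to the p-quinone, and no stereocentre is formed.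

Step 2
Reactants: 2 2-bromo-6-methylcyclohexa-2,5-diene-1,4-dione
Product: 4 1-bromo-2,5-dimethoxy-3-methylbenzene, via 2-bromo-6-methylbenzene-1,4-diol 3 (not isolated)
Conditions: Na2S2O4, THF/H2O, 23 °C; then KOH, Me2SO4, Bu4NBr (cat.), 23 °C
Reagents that add atoms: dimethyl sulfate, COS(=O)(=O)OC
Why: Dithionite reduction of the quinone followed by Williamson O-methylation of the hydroquinone under phase transfer should give the dimethyl ether without isolating the air-sensitive hydroquinone; no stereocentre is formed.

Step 3
Reactants: 5 3-methylcyclohex-2-en-1-one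
Product: 6 tert-butyl(dimethyl)[(3-methylcyclohexa-1,3-dien-1-yl)oxy]silane
Conditions: TBSOTf, Et3N, CH2Cl2, 0 to 23 °C (equilibrating)
Reagents that add atoms: tert-butyldimethylsilyl trifluoromethanesulfonate, CC(C)(C)[Si](C)(C)OS(=O)(=O)C(F)(F)F
Why: Soft enolisation of the enone under equilibrating conditions should give the thermodynamic, fully endocyclic 1-siloxy-1,3-diene; no stereocentre is formed.

Step 4
Reactants: 7 ethyl 2-methyl-3-oxobutanoate
Product: 8 ethyl 2-diazopropanoate
Conditions: 4-acetamidobenzenesulfonyl azide, DBU, MeCN, 0 to 23 °C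
Reagents that add atoms: 4-acetamidobenzenesulfonyl azide, CC(=O)Nc1ccc(cc1)S(=O)(=O)N=[N+]=[N-]
Why: Regitz deacylative diazo transfer: the azide adds to the enolate and the adduct fragments with loss of the acetyl group as the N-acetylsulfonamide; no stereocentre is formed.

Step 5
Reactants: 6 silyl dienol ether; 8 ethyl 2-diazopropanoate
Product: 9 ethyl (1S,6S)-3-{[tert-butyl(dimethyl)silyl]oxy}-1,7-dimethylbicyclo[4.1.0]hept-2-ene-7-carboxylate
Conditions: Rh2(PTTL)4 [dirhodium tetrakis(N-phthaloyl-tert-leucinate)] (1 mol %, whichever enantiomer leads to the 1S,6S series), slow addition of 8, hexanes/CH2Cl2, −78 °C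
Reagents that add atoms: none
Why: Rhodium-carbenoid cyclopropanation: the bulky chiral carboxylate catalyst at low temperature suppresses 1,2-hydride shift in the α-methyl carbenoid, the electrophilic carbenoid attacks the vinylogous terminus C10 of the siloxydiene so that the distal C5=C10 bond is cyclopropanated, the cis ring fusion is obligatory, and the catalyst selects the alkene face, which fixes C10 (C9 is left undefined because it is erased in step 10).

Step 6
Reactants: 9 cyclopropane ester; 4 1-bromo-2,5-dimethoxy-3-methylbenzene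
Product: 10 [(1S,6S)-3-{[tert-butyl(dimethyl)silyl]oxy}-1,7-dimethylbicyclo[4.1.0]hept-2-en-7-yl](2,5-dimethoxy-3-methylphenyl)methanone
Conditions: 4, n-BuLi, THF, −78 °C; then 9, −78 to 0 °C; pH 7 buffer
Reagents that add atoms: none
Why: Bromine–lithium exchange followed by addition–elimination of the aryllithium at the ester should stop at the ketone because the hindered, chelated ketone resists a second addition; the stereocentres are untouched.

Step 7
Reactants: 11 (ethenesulfonyl)benzene; 12 acetaldehyde
Product: 13 3-(benzenesulfonyl)but-3-en-2-ol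
Conditions: DABCO (0.5 equiv), 1,4-dioxane/H2O, 23 °C
Reagents that add atoms: none
Why: Morita–Baylis–Hillman reaction: DABCO adds to the vinyl sulfone and the α-sulfonyl carbanion adds to acetaldehyde; the carbinol stereocentre is racemic and is destroyed in step 10.

Step 8
Reactants: 13 3-(benzenesulfonyl)but-3-en-2-ol
Product: 14 3-(benzenesulfonyl)but-3-en-2-yl acetate
Conditions: Ac2O, pyridine, DMAP (cat.), CH2Cl2, 0 °C
Reagents that add atoms: acetic anhydride, CC(=O)OC(C)=O
Why: DMAP-catalysed O-acylation; no new stereocentre.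

Step 9
Reactants: 14 3-(benzenesulfonyl)but-3-en-2-yl acetate
Product: 15 2,3-bis(benzenesulfonyl)but-1-ene
Conditions: DABCO (1.0 equiv), then PhSO2Na, THF/H2O, 0 °C, short reaction time
Reagents that add atoms: sodium benzenesulfinate, [Na+].[O-]S(=O)c1ccccc1
Why: Tandem SN2′/SN2′ substitution of a Morita–Baylis–Hillman acetate: DABCO displaces acetate with allylic transposition and sulfinate displaces DABCO with a second transposition, so that under kinetic control the sulfonyl group should end on the methyl-bearing carbon and the 1,1-disubstituted alkene is kept (racemic; stereocentre destroyed in step 10).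

Step 10
Reactants: 10 aryl cyclopropyl ketone; 15 2,3-bis(benzenesulfonyl)but-1-ene
Product: 17 tricyclic C7-sulfonyl C3-silyl enol ether (ring B closed), via ring-opened vinyl sulfone samarium enolate 16 (not isolated)
Conditions: SmI2 (2.5 equiv, added slowly to 10 and 15 (2 equiv)), THF, −78 to 23 °C; aq. NaHCO3
Reagents that add atoms: none
Why: Proposed new method: Divalent samarium reduces the aryl ketone of 10 to a ketyl whose cyclopropane C5–C9 bond opens (strain release, allylic stabilisation by the C3=C4 silyl enol ether) to a trivalent-samarium enolate at C9 and a C5 siloxyallyl radical; this radical (or the allylsamarium formed by a second electron transfer) adds through C5 to the CH2 terminus of 15, loss of benzenesulfinate from the adduct (β-scission, then reduction by the second SmI2, or E1cB) leaves the (E)-vinyl sulfone 16, and the C9 enolate closes ring B, the only ring closed, by a 6-endo-trig Michael addition. The closest known reaction types are the SmI2-mediated ring-opening/radical-relay coupling of aryl cyclopropyl ketones with alkenes (formal [3+2]) and allylation by addition–fragmentation at 2-sulfonylallyl sulfones; the fragmenting sulfonyl group is chosen so that loss of sulfinate outruns the 5-exo return of the adduct radical to the enolate that gives the known five-membered ring, and joining these events with an enolate Michael closure into a [3+3] annulation is the new element. C5 is set by attack anti to the pseudoaxial C10 substituent (C6 enters α, the methyl stays β, giving the trans ring fusion); C9 is set by allylic 1,3-strain in the enolate (C10–H eclipses the enolate double bond, so the methyl becomes axial-β and the aroyl group equatorial); C8 is set by the (E)-geometry of the vinyl sulfone in a chair transition state (the methyl cis to C6 ends axial-α). The step needs attack through C5 and not C3 of the allyl system, which is secured because only C5-attack keeps the O–C3=C4 enol ether conjugation, and it needs the intermolecular bond to form at C5 before the enolate reacts, which is secured by the much higher rate of radical addition to the sulfonyl alkene compared with an intermolecular Michael reaction of the hindered tetrasubstituted samarium enolate. C10 is carried over from 10, and both C7 epimers are acceptable because the sulfone is removed in step 13.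

Step 11
Reactants: 17 tricyclic silyl enol ether; 18 benzyl prop-2-enoate
Product: 19 benzyl ester of the C4-alkylated 3-ketone (C4 and C7 epimers)
Conditions: TiCl4, CH2Cl2, −78 °C; aq. NaHCO3
Reagents that add atoms: none
Why: Mukaiyama–Michael reaction: the silyl enol ether can only react through C4, which places the side chain regiospecifically; the C4 configuration is not controlled here and is equilibrated in step 12.

Step 12
Reactants: 19 benzyl ester keto sulfone
Product: 20 C7-sulfonyl keto acid with the benzylic CH2 in place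
Conditions: H2 (4 atm), Pd/C, AcOH, HClO4 (cat.), 40 °C
Reagents that add atoms: none
Why: Acid-assisted hydrogenolysis over palladium should remove the benzylic carbonyl oxygen of the electron-rich aryl ketone (via the benzylic alcohol) and the O-benzyl group while the dialkyl ketone and the sulfone survive, and the acid equilibrates C4 to the equatorial side chain cis to the C5 methyl, which is the configuration of the target.

Step 13
Reactants: 20 C7-sulfonyl keto acid
Product: 21 O,O-dimethyl ether of the target
Conditions: Na(Hg) (6 %), Na2HPO4, MeOH/THF, −20 to 0 °C; then aq. HCl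
Reagents that add atoms: none
Why: Reductive desulfonylation with sodium amalgam (as in the Julia olefination sequence): electron transfer cleaves the C7–S bond and the carbanion is protonated, so C7 becomes a methylene group and no stereocentre is affected.

Step 14
Reactants: 21 O,O-dimethyl ether of the target
Product: 22 CNP0167047.1 (target)
Conditions: BBr3, CH2Cl2, −78 to 23 °C; H2O
Reagents that add atoms: none
Why: Lewis-acid cleavage of both aryl methyl ethers by BBr3 (bromide attacks the O-methyl group of the boron-complexed ether) should liberate the hydroquinone; no stereocentre is touched.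

**Compound list**

1 | 2-bromo-6-methylphenol | Cc1cccc(Br)c1O | starting material
2 | 2-bromo-6-methylcyclohexa-2,5-diene-1,4-dione | CC1=CC(=O)C=C(Br)C1=O | intermediate
3 | 2-bromo-6-methylbenzene-1,4-diol | Cc1cc(O)cc(Br)c1O | intermediate (not isolated)
4 | 1-bromo-2,5-dimethoxy-3-methylbenzene | COc1cc(C)c(OC)c(Br)c1 | intermediate
5 | 3-methylcyclohex-2-en-1-one | CC1=CC(=O)CCC1 | starting material
6 | tert-butyl(dimethyl)[(3-methylcyclohexa-1,3-dien-1-yl)oxy]silane | CC1=CCCC(O[Si](C)(C)C(C)(C)C)=C1 | intermediate
7 | ethyl 2-methyl-3-oxobutanoate | CCOC(=O)C(C)C(C)=O | starting material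
8 | ethyl 2-diazopropanoate | CCOC(=O)C(C)=[N+]=[N-] | intermediate
9 | ethyl (1S,6S)-3-{[tert-butyl(dimethyl)silyl]oxy}-1,7-dimethylbicyclo[4.1.0]hept-2-ene-7-carboxylate (C7 epimers; C1 = C5, C6 = C10, C7 = C9 of the decalin numbering) | CCOC(=O)C1(C)[C@]2(C)C=C(O[Si](C)(C)C(C)(C)C)CC[C@H]12 | intermediate
10 | [(1S,6S)-3-{[tert-butyl(dimethyl)silyl]oxy}-1,7-dimethylbicyclo[4.1.0]hept-2-en-7-yl](2,5-dimethoxy-3-methylphenyl)methanone (C7 epimers) | COc1cc(C)c(OC)c(c1)C(=O)C1(C)[C@]2(C)C=C(O[Si](C)(C)C(C)(C)C)CC[C@H]12 | intermediate
11 | (ethenesulfonyl)benzene (phenyl vinyl sulfone) | C=CS(=O)(=O)c1ccccc1 | starting material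
12 | acetaldehyde | CC=O | starting material
13 | 3-(benzenesulfonyl)but-3-en-2-ol (racemic) | CC(O)C(=C)S(=O)(=O)c1ccccc1 | intermediate
14 | 3-(benzenesulfonyl)but-3-en-2-yl acetate (racemic) | CC(OC(C)=O)C(=C)S(=O)(=O)c1ccccc1 | intermediate
15 | 2,3-bis(benzenesulfonyl)but-1-ene (racemic) | CC(C(=C)S(=O)(=O)c1ccccc1)S(=O)(=O)c1ccccc1 | intermediate
16 | diiodosamarium enolate of the ring-opened ketone: C9 enolate, C3 silyl enol ether, C5 (β-Me) carrying the (E)-2-(benzenesulfonyl)but-2-enyl group on the α face, 10α-H | COc1cc(C)c(OC)c(c1)C(O[Sm](I)I)=C(C)[C@H]2CCC(O[Si](C)(C)C(C)(C)C)=C[C@]2(C)C/C(S(=O)(=O)c3ccccc3)=C\C | intermediate (not isolated)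
17 | (2,5-dimethoxy-3-methylphenyl)[3-(benzenesulfonyl)-6-{[tert-butyl(dimethyl)silyl]oxy}-1,2,4a-trimethyl-1,2,3,4,4a,7,8,8a-octahydronaphthalen-1-yl]methanone; decalin numbering: 5β-Me, 8α-Me, 9β-Me, 10α-H, C7 epimers | COc1cc(C)c(OC)c(c1)C(=O)[C@]2(C)[C@H]3CCC(O[Si](C)(C)C(C)(C)C)=C[C@]3(C)CC(S(=O)(=O)c4ccccc4)[C@@H]2C | intermediate
18 | benzyl prop-2-enoate | C=CC(=O)OCc1ccccc1 | starting material
19 | benzyl 3-[7-(benzenesulfonyl)-5-(2,5-dimethoxy-3-methylbenzoyl)-5,6,8a-trimethyl-2-oxodecahydronaphthalen-1-yl]propanoate; decalin numbering: 5β-Me, 8α-Me, 9β-Me, 10α-H, C4 and C7 epimers | COc1cc(C)c(OC)c(c1)C(=O)[C@]2(C)[C@H]3CCC(=O)C(CCC(=O)OCc4ccccc4)[C@]3(C)CC(S(=O)(=O)c5ccccc5)[C@@H]2C | intermediate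
20 | 3-[7-(benzenesulfonyl)-5-[(2,5-dimethoxy-3-methylphenyl)methyl]-5,6,8a-trimethyl-2-oxodecahydronaphthalen-1-yl]propanoic acid; decalin numbering: C4 side chain β, 5β-Me, 8α-Me, 9β-Me, 10α-H, C7 epimers | COc1cc(C)c(OC)c(c1)C[C@]2(C)[C@H]3CCC(=O)[C@@H](CCC(=O)O)[C@]3(C)CC(S(=O)(=O)c4ccccc4)[C@@H]2C | intermediate
21 | 3-[(1S,4aR,5S,6S,8aR)-5-[(2,5-dimethoxy-3-methylphenyl)methyl]-5,6,8a-trimethyl-2-oxodecahydronaphthalen-1-yl]propanoic acid | COc1cc(C)c(OC)c(c1)C[C@]2(C)[C@H]3CCC(=O)[C@@H](CCC(=O)O)[C@]3(C)CC[C@@H]2C | intermediate
22 | 3-[(1S,4aR,5S,6S,8aR)-5-[(2,5-dihydroxy-3-methylphenyl)methyl]-5,6,8a-trimethyl-2-oxodecahydronaphthalen-1-yl]propanoic acid (CNP0167047.1) | Cc1cc(O)cc(C[C@]2(C)[C@H]3CCC(=O)[C@@H](CCC(=O)O)[C@]3(C)CC[C@@H]2C)c1O | target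

**Totals**

Total step count: 14. Longest linear sequence: 8 steps (steps 3, 5, 6, 10, 11, 12, 13, 14 from 5, or steps 1, 2, 6, 10–14 from 1).

**Steps most likely to fail**

1. Step 10 (proposed new method). What may go wrong: the C5 allyl radical or allylsamarium may be reduced or protonated before it is captured; capture may occur through C3; the adduct radical may return to the enolate before the sulfonyl group fragments, giving a five-membered ring; the Michael closure may be slow or unselective at C8/C9. The fallback uses known reactions stepwise, sets out from 10 and comes back at 21. Fluoride-induced desilylation of 10 (TBAF, AcOH, THF) opens the donor–acceptor cyclopropane by retro-Michael fragmentation to the enone 4-[1-(2,5-dimethoxy-3-methylphenyl)-1-oxopropan-2-yl]-3-methylcyclohex-2-en-1-one F1. Copper-catalysed conjugate addition of (R)-[3-(triethylsilyloxy)butyl]magnesium bromide (from (R)-butane-1,3-diol; CuBr·SMe2, then TIPSOTf), anti to the C10 substituent, should give the triisopropylsilyl enol ether with the triethylsilyl-protected side chain F2. Selective removal of the triethylsilyl group (PPTS, MeOH, 0 °C) gives the secondary alcohol F3, and TsCl/pyridine gives the tosylate F4. KHMDS then forms the only available enolate (C9) and an intramolecular SN2 alkylation with inversion at C8 should close ring B to the tricyclic triisopropylsilyl enol ether F5 (C9 controlled by allylic 1,3-strain as in step 10). Mukaiyama–Michael reaction with 18 (TiCl4) gives the benzyl ester diketone F6, and hydrogenolysis under the conditions of step 12 returns to 21.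

2. Step 5. What may go wrong: 1,2-hydride shift of the α-methyl carbenoid may outrun cyclopropanation of the hindered trisubstituted double bond; the carbenoid may add to the enol ether double bond; enantioface selection may be poor. The fallback sets out from 6 and comes back at 10. Cyclopropanation of 6 with tert-butyl diazoacetate, which has no β-hydrogen, under CuOTf with the (S,S)-tert-butyl bis(oxazoline) ligand (monovalent copper) should give the tert-butyl 3-silyloxy-1-methylbicyclo[4.1.0]hept-2-ene-7-carboxylate F7. Deprotonation with LDA at −78 °C and methylation with MeI installs the C7 methyl group, giving the tert-butyl 1,7-dimethyl ester F8. Addition of the aryllithium from 4 as in step 6 then gives 10.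

3. Step 6. What may go wrong: the aryllithium may fail to add to the doubly neopentyl ester, may add twice, or may open the donor–acceptor cyclopropane. The fallback sets out from 9 and comes back at 10. DIBAL-H reduction of 9 at −78 °C gives the cyclopropanecarbaldehyde F9. Addition of the aryllithium from 4 to this unhindered carbonyl gives the secondary benzylic alcohol F10, and Dess–Martin oxidation gives 10.

Further compounds
F1 | step 10 | 4-[1-(2,5-dimethoxy-3-methylphenyl)-1-oxopropan-2-yl]-3-methylcyclohex-2-en-1-one (ring stereocentre = C10 as in the target) | COc1cc(C)c(OC)c(c1)C(=O)C(C)[C@H]1CCC(=O)C=C1C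
F2 | step 10 | conjugate adduct: C3 triisopropylsilyl enol ether, C5 (β-Me) carrying an α-(3R)-3-(triethylsilyloxy)butyl group, 10α-H | COc1cc(C)c(OC)c(c1)C(=O)C(C)[C@H]2CCC(O[Si](C(C)C)(C(C)C)C(C)C)=C[C@]2(C)CC[C@@H](C)O[Si](CC)(CC)CC
F3 | step 10 | corresponding (3R)-3-hydroxybutyl compound | COc1cc(C)c(OC)c(c1)C(=O)C(C)[C@H]2CCC(O[Si](C(C)C)(C(C)C)C(C)C)=C[C@]2(C)CC[C@@H](C)O
F4 | step 10 | corresponding (3R)-3-(4-methylbenzenesulfonyloxy)butyl compound | COc1cc(C)c(OC)c(c1)C(=O)C(C)[C@H]2CCC(O[Si](C(C)C)(C(C)C)C(C)C)=C[C@]2(C)CC[C@@H](C)OS(=O)(=O)c3ccc(C)cc3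
F5 | step 10 | tricyclic C3 triisopropylsilyl enol ether without sulfone (5β-Me, 8α-Me, 9β-Me, 9α-aroyl, 10α-H) | COc1cc(C)c(OC)c(c1)C(=O)[C@]2(C)[C@H]3CCC(O[Si](C(C)C)(C(C)C)C(C)C)=C[C@]3(C)CC[C@@H]2C
F6 | step 10 | benzyl 3-[5-(2,5-dimethoxy-3-methylbenzoyl)-5,6,8a-trimethyl-2-oxodecahydronaphthalen-1-yl]propanoate (C4 epimers) | COc1cc(C)c(OC)c(c1)C(=O)[C@]2(C)[C@H]3CCC(=O)C(CCC(=O)OCc4ccccc4)[C@]3(C)CC[C@@H]2C
F7 | step 5 | tert-butyl 3-{[tert-butyl(dimethyl)silyl]oxy}-1-methylbicyclo[4.1.0]hept-2-ene-7-carboxylate (ring-fusion carbons as in 9) | CC(C)(C)OC(=O)C1[C@]2(C)C=C(O[Si](C)(C)C(C)(C)C)CC[C@H]12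
F8 | step 5 | tert-butyl 3-{[tert-butyl(dimethyl)silyl]oxy}-1,7-dimethylbicyclo[4.1.0]hept-2-ene-7-carboxylate (ring-fusion carbons as in 9) | CC(C)(C)OC(=O)C1(C)[C@]2(C)C=C(O[Si](C)(C)C(C)(C)C)CC[C@H]12
F9 | step 6 | 3-{[tert-butyl(dimethyl)silyl]oxy}-1,7-dimethylbicyclo[4.1.0]hept-2-ene-7-carbaldehyde (ring-fusion carbons as in 9) | O=CC1(C)[C@]2(C)C=C(O[Si](C)(C)C(C)(C)C)CC[C@H]12
F10 | step 6 | (3-{[tert-butyl(dimethyl)silyl]oxy}-1,7-dimethylbicyclo[4.1.0]hept-2-en-7-yl)(2,5-dimethoxy-3-methylphenyl)methanol (carbinol epimers) | COc1cc(C)c(OC)c(c1)C(O)C1(C)[C@]2(C)C=C(O[Si](C)(C)C(C)(C)C)CC[C@H]12
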